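## The problem

Target 17 is a depside. Ring A is a 2-hydroxy-6-pentylbenzoic acid oxygenated at C4, ring B is a 2,4-dimethoxy-6-propylbenzoyl group, and the only link between them is an aryl ester from the ring B carbonyl to O4 of ring A. There is no stereocentre, so the difficulties are regiochemistry and functional-group tolerance.

On ring A the C1 carboxyl sits between the C2 hydroxyl and the C6 pentyl chain, and only O4 is acylated. The two oxygens of a resorcinol must therefore be told apart, and the carbon between one of them and the chain must be functionalised. The ring B acid is substituted at both ortho positions, so the ester needs an activated acyl donor. Once made, the ester has a phenoxide leaving group and is cleaved by hydroxide, alkoxide and other hard nucleophiles. The free acid is a salicylic acid with a second oxygen para to the carboxyl and can lose CO2 on heating or in strong acid. Freeing the C1 carboxyl from an alkyl ester by saponification is therefore excluded, and the last steps must be cold and close to neutral.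

The enabling feature is that C1 of ring A is C4 of olivetol, ortho to one hydroxyl and para to the other, which is where electrophilic bromination is expected to go. A bromine there is a latent carboxyl and also makes the two hydroxyls unequal: O2 lies beside the halogen and O4 is remote. The C1–Br bond can be converted into C1–CO2H reductively with CO2 at a nickel-catalysed cathode, with no hydroxide present.

## Retrosynthesis

**O2–Si bond, 17 from 16.** The final operation is cleavage of the silyl ether on O2 of acid 16. This is the mildest step available and is placed last so that nothing harsher follows the appearance of the sensitive hydroxy acid. Compound 16 differs from 17 only by the silyl group. The forward step must avoid basic conditions, which would attack the depside ester, and heat, which would risk decarboxylation.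

**C1–carboxyl bond, 16 from 13 and 14.** The C1–CO2H bond is cut to leave bromide 13 and carbon dioxide 14, with magnesium carboxylate 15 in between. Cutting the depside ester first would require a ring A that already carries the carboxyl. That carboxyl would have to be masked as an ester and unmasked beside the aryl ester, or left free to compete in the acylation. Introducing the carboxyl last, as the free acid, removes that protecting group. Precursor 13 is reachable from olivetol 9 in three steps. The forward reaction must reduce C–Br without touching the aryl benzoate and must find no proton to quench the aryl–nickel intermediate.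

**O2–Si bond of the precursor, 13 from 11 and 12.** The silyl group from chloride 12 removes the only acidic proton of phenol 11. It is inert at the cathode and comes off later without base. The forward step is a routine silylation that must leave the ester alone.

**Ester C–O bond, 11 from 10 and 8.** The acyl–O4 bond is cut to give bromoresorcinol 10 and acid chloride 8. In 10 the hydroxyl next to bromine is shielded and inductively deactivated, while the other is flanked by two hydrogens, so a hindered acyl chloride should take the remote oxygen. Acylating olivetol 9 before bromination is the neighbouring option. It would leave a later bromination to choose among three ring A positions and the electron-rich ring B, so the halogen goes in first.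

**C–Br bond, 10 from 9.** The bromine is removed to give commercial olivetol 9. Positions 4 and 6 of 9 are equivalent and doubly activated, so one equivalent of electrophilic bromine should give a single monobromide. The forward step must be stopped before the second bromination.

**Ring B carbonyl, 8 from 7, 6 and 4.** Acid chloride 8 comes from acid 7, which comes from aldehyde 6. The aryl–CHO bond of 6 is cut to give 1,3-dimethoxy-5-propylbenzene 4, with iminium salt 5 as the intermediate. Formylation of 4 must go para to one methoxy group, ortho to the other and next to the propyl chain. The position between the two methoxy groups is more crowded, so this is the expected site.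

**Propyl chain, 4 from 3, 1 and 2.** The side chain is cut at the benzylic C–C double bond of alkene 3, which comes from commercial aldehyde 1 and phosphonium salt 2. Olefination followed by hydrogenation delivers the propyl group in two routine steps with the methoxy pattern already in place.

## Roads not taken

**Alternative 1: ring A by Diels–Alder with the aroyloxy group aboard.**
- Cut: C1–C2 and C5–C6 of ring A. The forward step is a thermal cycloaddition of 4-methoxy-4-(trimethylsilyloxy)buta-1,3-dien-2-yl 2,4-dimethoxy-6-propylbenzoate A2 with benzyl oct-2-ynoate A3. Elimination of the methoxy group and loss of silicon then give benzyl 4-[(2,4-dimethoxy-6-propylbenzoyl)oxy]-2-hydroxy-6-pentylbenzoate A1, and hydrogenolysis of the benzyl ester finishes the synthesis.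
- Merits: all four ring A substituents are placed by the polarity of diene and dienophile, so no bromination selectivity and no differentiation of two phenols is needed. The carboxyl is freed by hydrogenolysis, which is as safe for the depside as the fluoride step used here. In regiocontrol this road is better than the chosen one.
- Weak points: A2 is a ketene acetal carrying an enol aroate. Making it requires strong base and silylation beside an acyl group that can migrate to carbon. Its C3 acyloxy group makes it a poorer diene than the siloxy analogues, and A3, with an alkyl group on the β-carbon, is a sluggish dienophile, so the pair would need heat that the ketene acetal may not survive.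
- Comparison: the chosen plan buys ring A intact as olivetol 9 and uses only standard reactions up to the key step. The price is one site-selective acylation.

**Alternative 2: biomimetic ring B by acylketene capture and aldol aromatisation.**
- Cut: the ester C–O bond and the C2–C7 bond of a polyketide chain. Heating 6-(2,4-dioxoheptyl)-2,2-dimethyl-4H-1,3-dioxin-4-one A5 opens the dioxinone to acylketene A6 (dec-1-ene-1,3,5,7-tetrone). The free C4 hydroxyl of benzyl 2-(benzyloxy)-4-hydroxy-6-pentylbenzoate A7 traps it as aryl 3,5,7-trioxodecanoate A8, which cyclises and aromatises to benzyl 2-(benzyloxy)-4-[(2,4-dihydroxy-6-propylbenzoyl)oxy]-6-pentylbenzoate A4.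
- Merits: the hindered ester bond is formed before ring B exists, by addition of a phenol to an unhindered ketene. This is a real advantage over acylation with the di-ortho-substituted chloride 8. Ester and ring B arise in one flask.
- Weak points: ring B emerges as a free resorcinol. Both phenols must then be methylated with base next to the aryl ester, and one of them is hydrogen-bonded to the ester carbonyl. A8 can also close through oxygen to a pyrone and expel A7. A7 itself needs the less reactive, hydrogen-bonded O2 benzylated while O4 stays free, which costs extra protecting-group steps. A5 is a multistep compound, and two benzyl groups must be removed at the end.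
- Comparison: the chosen plan has ring B with its methyl ethers from aldehyde 1 onward and no late methylation, and is clearly shorter. It accepts the hindered acylation, which DMAP catalysis and an unhindered phenol should make workable.

**Alternative 3: carboxylate oxygen as nucleophile, copper O-arylation at ring A C4.**
- Cut: the ring A C4–O bond. Acid 7 and tert-butyl 2-(methoxymethoxy)-6-pentyl-4-(4,4,5,5-tetramethyl-1,3,2-dioxaborolan-2-yl)benzoate A10 are coupled with Cu(OTf)2 and a base under air to give tert-butyl 4-[(2,4-dimethoxy-6-propylbenzoyl)oxy]-2-(methoxymethoxy)-6-pentylbenzoate A9. Acid then removes both protecting groups.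
- Merits: the bond forms at the carboxylate oxygen, away from the crowded carbonyl carbon, and no choice between two phenols arises. On these two points it is at least as good as the chosen plan.
- Weak points: oxidative copper coupling of carboxylic acids with aryl boronates is less general than with phenols or amines, and protodeboronation and hydroxylation of A10 compete. A10 must be built from a 2-hydroxy-6-pentylbenzoate that is not a commodity chemical. The end game exposes the decarboxylation-prone hydroxy acid to the strong acid needed for the tert-butyl ester.
- Comparison: the chosen plan starts with O4 already on the ring, needs no boron chemistry, and ends with a cold fluoride step instead of strong acid.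

Key step: step 9

Assumption: alkene 3 is carried forward as its E/Z mixture because step 2 removes the double bond, and acid chloride 8 is used crude after evaporation.

## Route

Step 1
Reactants: 1 3,5-dimethoxybenzaldehyde; 2 ethyltriphenylphosphonium bromide
Product: 3 1,3-dimethoxy-5-(prop-1-en-1-yl)benzene (E/Z mixture)
Conditions: KOt-Bu, THF, 0 °C to rt
Reagents that add atoms: ethyltriphenylphosphonium bromide (2), CC[P+](c1ccccc1)(c1ccccc1)c1ccccc1.[Br-]
Why: Wittig olefination of an aromatic aldehyde with the unstabilised ylide made from 2 is routine; the alkene geometry does not matter because step 2 saturates the double bond.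

Step 2
Reactants: 3 1,3-dimethoxy-5-(prop-1-en-1-yl)benzene
Product: 4 1,3-dimethoxy-5-propylbenzene
Conditions: H2 (1 atm), 10% Pd/C, EtOAc, rt
Reagents that add atoms: none
Why: Catalytic hydrogenation of a styrene-type alkene over Pd/C is fast at atmospheric pressure and leaves the aryl methyl ethers untouched.

Step 3
Reactants: 4 1,3-dimethoxy-5-propylbenzene
Product: 6 2,4-dimethoxy-6-propylbenzaldehyde, via aryl iminium chloride 5 (not isolated)
Conditions: POCl3, DMF, 0 °C to 70 °C; then ice-water
Reagents that add atoms: N,N-dimethylformamide, CN(C)C=O; water, O
Why: Vilsmeier–Haack formylation of a 1,3-dimethoxy-5-alkylbenzene should go para to one methoxy group and ortho to the other, next to the alkyl chain, because the position between the two methoxy groups is more crowded; water then hydrolyses iminium salt 5 to the aldehyde.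

Step 4
Reactants: 6 2,4-dimethoxy-6-propylbenzaldehyde
Product: 7 2,4-dimethoxy-6-propylbenzoic acid
Conditions: NaClO2, NaH2PO4, 2-methyl-2-butene (excess), t-BuOH/H2O, 0 °C to rt
Reagents that add atoms: sodium chlorite, [Na+].[O-]Cl=O
Why: Pinnick oxidation converts hindered, electron-rich benzaldehydes into the acids under buffered conditions; the excess alkene traps hypochlorous acid so that ring B is not chlorinated.

Step 5
Reactants: 7 2,4-dimethoxy-6-propylbenzoic acid
Product: 8 2,4-dimethoxy-6-propylbenzoyl chloride
Conditions: (COCl)2, DMF (cat.), CH2Cl2, 0 °C to rt; evaporate, use crude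
Reagents that add atoms: oxalyl chloride, O=C(Cl)C(=O)Cl
Why: Acid chloride formation with oxalyl chloride and catalytic DMF proceeds at room temperature without cleaving the methyl ethers, and gives the activated acyl donor that a di-ortho-substituted acid needs.

Step 6
Reactants: 9 olivetol (5-pentylbenzene-1,3-diol)
Product: 10 4-bromo-5-pentylbenzene-1,3-diol
Conditions: NBS (1.0 equiv, slow addition), MeCN, −30 °C to 0 °C
Reagents that add atoms: N-bromosuccinimide, O=C1CCC(=O)N1Br
Why: Electrophilic aromatic bromination of a 5-alkylresorcinol should go to C4 (equivalent to C6), ortho to one hydroxyl and para to the other, in preference to the flanked C2; one equivalent added slowly in the cold limits the 4,6-dibromide.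

Step 7
Reactants: 10 4-bromo-5-pentylbenzene-1,3-diol; 8 2,4-dimethoxy-6-propylbenzoyl chloride
Product: 11 4-bromo-3-hydroxy-5-pentylphenyl 2,4-dimethoxy-6-propylbenzoate
Conditions: Et3N, DMAP (cat.), CH2Cl2, −20 °C to rt; 8 added slowly to 10 (1.2 equiv)
Reagents that add atoms: none
Why: DMAP-catalysed esterification of a phenol with an acyl chloride; the hydroxyl para to bromine is flanked by two hydrogens and is the more nucleophilic, while the one ortho to bromine is shielded and inductively deactivated, so the hindered chloride should acylate the remote oxygen, as monofunctionalisation of 4-halo-resorcinols generally does.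

Step 8
Reactants: 11 4-bromo-3-hydroxy-5-pentylphenyl 2,4-dimethoxy-6-propylbenzoate; 12 tert-butyldimethylsilyl chloride
Product: 13 4-bromo-3-[(tert-butyldimethylsilyl)oxy]-5-pentylphenyl 2,4-dimethoxy-6-propylbenzoate
Conditions: TBSCl, imidazole, DMF, rt
Reagents that add atoms: tert-butyldimethylsilyl chloride (12), CC(C)(C)[Si](C)(C)Cl
Why: Silylation of a phenol with TBSCl and imidazole is standard, tolerates an ortho bromine and is neutral enough to leave the aryl ester intact.

Step 9
Reactants: 13 4-bromo-3-[(tert-butyldimethylsilyl)oxy]-5-pentylphenyl 2,4-dimethoxy-6-propylbenzoate; 14 carbon dioxide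
Product: 16 2-[(tert-butyldimethylsilyl)oxy]-4-[(2,4-dimethoxy-6-propylbenzoyl)oxy]-6-pentylbenzoic acid, via bromomagnesium carboxylate 15 (not isolated)
Conditions: NiBr2(bpy) (10 mol%, bpy = 2,2'-bipyridine), CO2 (1 atm), Mg anode, carbon-fibre cathode, n-Bu4NBF4, dry DMF, constant current, undivided cell, 10–20 °C; then cold 1 M HCl
Reagents that add atoms: carbon dioxide (14), O=C=O
Why: The cathode reduces NiBr2(bpy), a complex of divalent nickel, to a zerovalent nickel bipyridine complex that inserts into the C1–Br bond of 13; one-electron reduction of the arylnickel bromide gives an aryl complex of monovalent nickel that adds to CO2, and magnesium ions from the dissolving anode take up the carboxylate as 15 while nickel returns to the cycle. The closest known reaction type is the nickel-catalysed electroreductive carboxylation of aryl halides with CO2 at a sacrificial magnesium anode, applied here to a di-ortho-substituted bromide. One C–C bond forms, no ring closes and no stereocentre is created. The step needs reduction of C–Br in preference to the aryl benzoate; the catalyst turns over at a potential well short of that at which aryl esters accept electrons directly, and the bipyridine-ligated zerovalent nickel is not expected to insert into the ester C–O bond at room temperature. It also needs carboxylation to outrun protonation and biaryl coupling; the O2 silyl ether removes the only acidic proton, the DMF is dry and saturated with CO2, and the two ortho substituents disfavour the bimolecular aryl transfer that leads to homocoupling. Cold dilute acid releases acid 16 from 15 without harming the depside ester, and any loss or oxygen-to-oxygen shift of the silyl group at this stage is harmless because step 10 removes it.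

Step 10
Reactants: 16 2-[(tert-butyldimethylsilyl)oxy]-4-[(2,4-dimethoxy-6-propylbenzoyl)oxy]-6-pentylbenzoic acid
Product: 17 4-[(2,4-dimethoxy-6-propylbenzoyl)oxy]-2-hydroxy-6-pentylbenzoic acid
Conditions: HF·pyridine, THF, 0 °C to rt
Reagents that add atoms: none
Why: Cleavage of an aryl silyl ether by HF·pyridine is acidic and non-basic, so the aryl ester is not attacked and no phenoxide is generated; the reaction is kept cold to avoid decarboxylation of the hydroxy acid.

## Compound list

1 | 3,5-dimethoxybenzaldehyde | COc1cc(C=O)cc(OC)c1 | starting material
2 | ethyltriphenylphosphonium bromide | CC[P+](c1ccccc1)(c1ccccc1)c1ccccc1.[Br-] | starting material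
3 | 1,3-dimethoxy-5-(prop-1-en-1-yl)benzene (E/Z mixture) | CC=Cc1cc(OC)cc(OC)c1 | intermediate
4 | 1,3-dimethoxy-5-propylbenzene | CCCc1cc(OC)cc(OC)c1 | intermediate
5 | N-[(2,4-dimethoxy-6-propylphenyl)methylidene]-N-methylmethanaminium chloride (not isolated) | CCCc1cc(OC)cc(OC)c1C=[N+](C)C.[Cl-] | intermediate
6 | 2,4-dimethoxy-6-propylbenzaldehyde | CCCc1cc(OC)cc(OC)c1C=O | intermediate
7 | 2,4-dimethoxy-6-propylbenzoic acid | CCCc1cc(OC)cc(OC)c1C(=O)O | intermediate
8 | 2,4-dimethoxy-6-propylbenzoyl chloride | CCCc1cc(OC)cc(OC)c1C(=O)Cl | intermediate
9 | olivetol (5-pentylbenzene-1,3-diol) | CCCCCc1cc(O)cc(O)c1 | starting material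
10 | 4-bromo-5-pentylbenzene-1,3-diol | CCCCCc1cc(O)cc(O)c1Br | intermediate
11 | 4-bromo-3-hydroxy-5-pentylphenyl 2,4-dimethoxy-6-propylbenzoate | CCCCCc1cc(OC(=O)c2c(CCC)cc(OC)cc2OC)cc(O)c1Br | intermediate
12 | tert-butyldimethylsilyl chloride | CC(C)(C)[Si](C)(C)Cl | starting material
13 | 4-bromo-3-[(tert-butyldimethylsilyl)oxy]-5-pentylphenyl 2,4-dimethoxy-6-propylbenzoate | CCCCCc1cc(OC(=O)c2c(CCC)cc(OC)cc2OC)cc(O[Si](C)(C)C(C)(C)C)c1Br | intermediate
14 | carbon dioxide | O=C=O | starting material
15 | bromomagnesium 2-[(tert-butyldimethylsilyl)oxy]-4-[(2,4-dimethoxy-6-propylbenzoyl)oxy]-6-pentylbenzoate (not isolated) | CCCCCc1cc(OC(=O)c2c(CCC)cc(OC)cc2OC)cc(O[Si](C)(C)C(C)(C)C)c1C(=O)[O-].[Mg+2].[Br-] | intermediate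
16 | 2-[(tert-butyldimethylsilyl)oxy]-4-[(2,4-dimethoxy-6-propylbenzoyl)oxy]-6-pentylbenzoic acid | CCCCCc1cc(OC(=O)c2c(CCC)cc(OC)cc2OC)cc(O[Si](C)(C)C(C)(C)C)c1C(=O)O | intermediate
17 | 4-[(2,4-dimethoxy-6-propylbenzoyl)oxy]-2-hydroxy-6-pentylbenzoic acid | CCCCCc1cc(OC(=O)c2c(CCC)cc(OC)cc2OC)cc(O)c1C(=O)O | target

## Step count and risk

Total step count: 10. Longest linear sequence: 9 steps (steps 1, 2, 3, 4, 5, 7, 8, 9, 10). The ring A branch (step 6) joins at step 7.

**Step 9 (key step).** Oxidative addition at the di-ortho-substituted C1–Br bond may be slow. The current could then be spent on CO2 reduction, on hydrodebromination by adventitious water, or on reductive cleavage of the aryl ester once the potential drifts negative. Fallback: from 13, palladium-catalysed alkoxycarbonylation (Pd(OAc)2, Xantphos, CO, benzyl alcohol, Et3N, toluene, heat) would give benzyl 2-[(tert-butyldimethylsilyl)oxy]-4-[(2,4-dimethoxy-6-propylbenzoyl)oxy]-6-pentylbenzoate F1. Hydrogenolysis of the benzyl ester (H2, 10% Pd/C, EtOAc, rt), which is neutral and spares the depside, would return to the route at 16.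

**Step 7.** Site selection between the two hydroxyls of 10 may be incomplete, and double acylation may occur. The hydroxyl ortho to bromine is the more acidic, so it can compete under basic conditions. Fallback: from olivetol 9, substoichiometric silylation with 12 (imidazole, DMF, unreacted 9 recycled) would give 3-[(tert-butyldimethylsilyl)oxy]-5-pentylphenol F2. Bromination with NBS in MeCN para to the single free hydroxyl would give 4-bromo-3-[(tert-butyldimethylsilyl)oxy]-5-pentylphenol F3. Acylation of the only remaining phenol with 8 (Et3N, DMAP, CH2Cl2) would rejoin the route at 13. This bypass also avoids bromination of the doubly activated free resorcinol in step 6.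

**Step 3.** Formylation may partly take the position between the two methoxy groups, and the isomeric aldehydes may be hard to separate. Fallback: from 4, bromination with NBS in MeCN, which is reliably para to a methoxy group, would give 1-bromo-2,4-dimethoxy-6-propylbenzene F4. Bromine–lithium exchange (n-BuLi, THF, −78 °C), quenching with CO2 and acidification would rejoin the route at 7.

**Step 10.** Fluoride may cleave the depside link in competition with desilylation, and the freed hydroxy acid may decarboxylate during work-up or concentration. Fallback: from 11, benzylation (benzyl bromide, K2CO3, acetone, rt) would give 3-(benzyloxy)-4-bromo-5-pentylphenyl 2,4-dimethoxy-6-propylbenzoate F5. The same nickel-catalysed electrocarboxylation would give 2-(benzyloxy)-4-[(2,4-dimethoxy-6-propylbenzoyl)oxy]-6-pentylbenzoic acid F6. Hydrogenolysis (H2, 10% Pd/C, EtOAc, rt) would reach 17 without fluoride or acid.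

## Further compounds

F1 | step 9 | benzyl 2-[(tert-butyldimethylsilyl)oxy]-4-[(2,4-dimethoxy-6-propylbenzoyl)oxy]-6-pentylbenzoate | CCCCCc1cc(OC(=O)c2c(CCC)cc(OC)cc2OC)cc(O[Si](C)(C)C(C)(C)C)c1C(=O)OCc1ccccc1
F2 | step 7 | 3-[(tert-butyldimethylsilyl)oxy]-5-pentylphenol | CCCCCc1cc(O)cc(O[Si](C)(C)C(C)(C)C)c1
F3 | step 7 | 4-bromo-3-[(tert-butyldimethylsilyl)oxy]-5-pentylphenol | CCCCCc1cc(O)cc(O[Si](C)(C)C(C)(C)C)c1Br
F4 | step 3 | 1-bromo-2,4-dimethoxy-6-propylbenzene | CCCc1cc(OC)cc(OC)c1Br
F5 | step 10 | 3-(benzyloxy)-4-bromo-5-pentylphenyl 2,4-dimethoxy-6-propylbenzoate | CCCCCc1cc(OC(=O)c2c(CCC)cc(OC)cc2OC)cc(OCc2ccccc2)c1Br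
F6 | step 10 | 2-(benzyloxy)-4-[(2,4-dimethoxy-6-propylbenzoyl)oxy]-6-pentylbenzoic acid | CCCCCc1cc(OC(=O)c2c(CCC)cc(OC)cc2OC)cc(OCc2ccccc2)c1C(=O)O
A1 | alternative 1 | benzyl 4-[(2,4-dimethoxy-6-propylbenzoyl)oxy]-2-hydroxy-6-pentylbenzoate | CCCCCc1cc(OC(=O)c2c(CCC)cc(OC)cc2OC)cc(O)c1C(=O)OCc1ccccc1
A2 | alternative 1 | 4-methoxy-4-(trimethylsilyloxy)buta-1,3-dien-2-yl 2,4-dimethoxy-6-propylbenzoate | C=C(OC(=O)c1c(CCC)cc(OC)cc1OC)C=C(OC)O[Si](C)(C)C
A3 | alternative 1 | benzyl oct-2-ynoate | CCCCCC#CC(=O)OCc1ccccc1
A4 | alternative 2 | benzyl 2-(benzyloxy)-4-[(2,4-dihydroxy-6-propylbenzoyl)oxy]-6-pentylbenzoate | CCCCCc1cc(OC(=O)c2c(CCC)cc(O)cc2O)cc(OCc2ccccc2)c1C(=O)OCc1ccccc1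
A5 | alternative 2 | 6-(2,4-dioxoheptyl)-2,2-dimethyl-4H-1,3-dioxin-4-one | CCCC(=O)CC(=O)CC1=CC(=O)OC(C)(C)O1
A6 | alternative 2 | dec-1-ene-1,3,5,7-tetrone (acylketene) | O=C=CC(=O)CC(=O)CC(=O)CCC
A7 | alternative 2 | benzyl 2-(benzyloxy)-4-hydroxy-6-pentylbenzoate | CCCCCc1cc(O)cc(OCc2ccccc2)c1C(=O)OCc1ccccc1
A8 | alternative 2 | benzyl 2-(benzyloxy)-6-pentyl-4-[(3,5,7-trioxodecanoyl)oxy]benzoate | CCCCCc1cc(OC(=O)CC(=O)CC(=O)CC(=O)CCC)cc(OCc2ccccc2)c1C(=O)OCc1ccccc1
A9 | alternative 3 | tert-butyl 4-[(2,4-dimethoxy-6-propylbenzoyl)oxy]-2-(methoxymethoxy)-6-pentylbenzoate | CCCCCc1cc(OC(=O)c2c(CCC)cc(OC)cc2OC)cc(OCOC)c1C(=O)OC(C)(C)C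
A10 | alternative 3 | tert-butyl 2-(methoxymethoxy)-6-pentyl-4-(4,4,5,5-tetramethyl-1,3,2-dioxaborolan-2-yl)benzoate | CCCCCc1cc(B2OC(C)(C)C(C)(C)O2)cc(OCOC)c1C(=O)OC(C)(C)C
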